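**Plan**
1. Retrosynthesis: the two benzyl ethers of ring B come off last. Ring A is cut at C4a–C5 and C8–C8a, so it is annulated onto C5=C6 of a dihydropyranone. Ring C is cut at C2–C3 and O1–C8a (hetero-Diels–Alder).
2. Enabling feature: ring C is a 2-aryl-3-methoxy-tetrahydropyran-4-one whose O1–C2 unit is the carbonyl group of the ring B aldehyde; C3, C4, C4a and C8a map onto a 1,4-dimethoxy-2-silyloxybutadiene.
3. Forward order: aldehyde 3 and diene 7 are made separately and ring C closes in the catalytic asymmetric [4+2] step. Ring A is then built on C5–C6 by vinylogous Mukaiyama–Michael addition of a four-carbon dienolate, Saegusa–Ito oxidation and acylative cycloaromatisation; hydrogenolysis ends the route.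
4. Stereochemistry: C2 is set by the chiral salen complex of trivalent chromium (aldehyde face). C3 is brought to the 2,3-trans arrangement by acid equilibration of the enolisable α-carbon. All later steps avoid strong base, which would open ring C by β-elimination of O1 and racemise C2.

Key step: step 6

Remark: 4 and 11 are taken to be catalogue compounds; each is otherwise one acylation step from methoxyacetyl chloride.

**Step 1**
Reactants: 1 2-methoxybenzene-1,4-diol
Product: 2 1,4-bis(benzyloxy)-2-methoxybenzene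
Conditions: BnBr (2.4 equiv), K2CO3, DMF, 60 °C, argon
Reagents that add atoms: benzyl bromide BrCc1ccccc1
Why: Williamson ether synthesis of both phenols should be clean when air is excluded, since the hydroquinone would otherwise oxidise under carbonate.

**Step 2**
Reactants: 2 1,4-bis(benzyloxy)-2-methoxybenzene
Product: 3 2,5-bis(benzyloxy)-4-methoxybenzaldehyde
Conditions: POCl3, DMF, 0 → 70 °C; then aq. NaOAc
Reagents that add atoms: N,N-dimethylformamide CN(C)C=O; water O
Why: Vilsmeier–Haack formylation should occur at the one position that is para to the methoxy group and ortho to a benzyloxy group, the pattern known from 1,2,4-trialkoxybenzenes.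

**Step 3**
Reactants: 4 N,2-dimethoxy-N-methylacetamide
Product: 5 1-methoxybut-3-yn-2-one
Conditions: HC≡CMgBr, THF, 0 °C; inverse quench into cold aq. NaHSO4
Reagents that add atoms: ethynylmagnesium bromide C#C[Mg]Br
Why: Acylation of the alkynyl Grignard reagent by the N-methoxy-N-methylamide stops at the ketone because the chelated tetrahedral adduct survives until the acidic quench, which also keeps the freed amine from adding to the ynone.

**Step 4**
Reactants: 5 1-methoxybut-3-yn-2-one
Product: 6 (E)-1,4-dimethoxybut-3-en-2-one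
Conditions: MeOH (1.5 equiv), DABCO (10 mol %), CH2Cl2, 0 → 25 °C
Reagents that add atoms: methanol CO
Why: Amine-catalysed oxa-Michael addition of methanol to a terminal ynone gives the (E)-β-methoxy enone, the thermodynamic geometry.

**Step 5**
Reactants: 6 (E)-1,4-dimethoxybut-3-en-2-one
Product: 7 (1Z,3E)-2-(tert-butyldimethylsilyloxy)-1,4-dimethoxybuta-1,3-diene
Conditions: TBSOTf, Et3N, Et2O, 0 °C
Reagents that add atoms: tert-butyldimethylsilyl trifluoromethanesulfonate CC(C)(C)[Si](C)(C)OS(=O)(=O)C(F)(F)F
Why: Silyl enol ether formation by soft enolisation can only remove a proton from the methoxymethylene carbon and, as for other α-alkoxy ketones, should place the methoxy and silyloxy groups cis.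

**Step 6**
Reactants: 3 2,5-bis(benzyloxy)-4-methoxybenzaldehyde; 7 (1Z,3E)-2-(tert-butyldimethylsilyloxy)-1,4-dimethoxybuta-1,3-diene
Product: 10 (2R,3R)-2-[2,5-bis(benzyloxy)-4-methoxyphenyl]-3-methoxy-2,3-dihydro-4H-pyran-4-one, via all-cis cycloadduct 8 (not isolated), via 2,3-cis enone 9 (not isolated)
Conditions: (S,S)-(salen)CrBF4 (5 mol %; salen = N,N′-bis(3,5-di-tert-butylsalicylidene)cyclohexane-1,2-diaminate; trivalent chromium; from (salen)CrCl and AgBF4), 4 Å molecular sieves, t-BuOMe, −20 → 0 °C; then CF3CO2H, CH2Cl2, 0 → 25 °C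
Reagents that add atoms: none
Why: The cationic trivalent chromium centre binds the aldehyde oxygen of 3 and diene 7 adds in a concerted, asynchronous [4+2] cycloaddition (a Mukaiyama aldol followed by cyclisation would form the same bonds): the methoxy-bearing silyl enol ether carbon bonds to the aldehyde carbon (C2–C3) and the aldehyde oxygen bonds to the methoxymethine terminus (O1–C8a), as in known catalytic asymmetric hetero-Diels–Alder reactions of aryl aldehydes with 1-methoxy-3-silyloxydienes, 4-oxygenated ones included. Ring C closes as a six-membered ring by this [4+2] cycloaddition, and trifluoroacetic acid then expels methanol and the silyl group from 8 to give enone 9. C2 is set by the chiral salen ligand, which shields one face of the bound aldehyde; the (S,S) complex is proposed by analogy with the parent benzaldehyde reaction, where the (R,R) complex delivers the diene to the Re face whereas the Si face is needed here, and the sense is to be confirmed on the first run. C3 arises cis to the aryl group from the endo transition state of the (1Z,3E) diene and is then equilibrated by the acid through the C3 enol to the 2,3-trans compound 10, expected to be the more stable epimer. Regioselectivity is secured because both donor groups of the diene push towards the silyl enol ether terminus; reactivity towards an electron-rich aldehyde is helped by the non-coordinating counter-ion, the sieves and the extra 4-methoxy donor of the diene.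

**Step 7**
Reactants: 11 tert-butyl methoxyacetate
Product: 12 tert-butyl 2-methoxy-3-oxobutanoate (racemic)
Conditions: LiN(iPr)2, THF, −78 °C; MeC(O)N(OMe)Me, −78 → 0 °C; aq. NH4Cl
Reagents that add atoms: N-methoxy-N-methylacetamide CC(=O)N(C)OC
Why: Crossed Claisen-type acylation of the lithium ester enolate with an N-methoxy-N-methylamide should give the β-keto ester without double acylation because the chelated adduct collapses only on work-up; the new stereocenter is racemic and disappears in step 8.

**Step 8**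
Reactants: 12 tert-butyl 2-methoxy-3-oxobutanoate
Product: 13 tert-butyl 2,3-dimethoxybut-2-enoate (E/Z mixture)
Conditions: KN(SiMe3)2, 18-crown-6, THF, −78 °C; Me2SO4, −78 → 0 °C
Reagents that add atoms: dimethyl sulfate COS(=O)(=O)OC
Why: O-alkylation of the crown-ether-separated potassium enolate of a 2-substituted β-keto ester with a hard methylating agent should give the β-methoxy enoate, whose double-bond geometry does not matter later.

**Step 9**
Reactants: 13 tert-butyl 2,3-dimethoxybut-2-enoate
Product: 14 [(1-tert-butoxy-2,3-dimethoxybuta-1,3-dien-1-yl)oxy]trimethylsilane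
Conditions: LiN(iPr)2, THF, −78 °C; Me3SiCl; non-aqueous work-up, distillation
Reagents that add atoms: chlorotrimethylsilane C[Si](C)(C)Cl
Why: γ-Deprotonation of the β-alkoxy enoate and O-silylation of the dienolate (silyl ketene acetal formation) should give the 1-alkoxy-1-silyloxy diene, as is standard for 3-methoxycrotonates.

**Step 10**
Reactants: 10 (2R,3R)-2-[2,5-bis(benzyloxy)-4-methoxyphenyl]-3-methoxy-2,3-dihydro-4H-pyran-4-one; 14 [(1-tert-butoxy-2,3-dimethoxybuta-1,3-dien-1-yl)oxy]trimethylsilane
Product: 15 tert-butyl 4-[(2R,3R)-2-[2,5-bis(benzyloxy)-4-methoxyphenyl]-3-methoxy-4-(trimethylsilyloxy)-3,6-dihydro-2H-pyran-6-yl]-2,3-dimethoxybut-2-enoate (pyran numbered as in 10; C6 epimers and E/Z mixture; used crude)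
Conditions: Me3SiOTf (10 mol %), CH2Cl2, −78 °C; pyridine quench
Reagents that add atoms: none
Why: Vinylogous Mukaiyama–Michael addition: O-silylation of the enone gives a 4-silyloxy oxocarbenium ion that is attacked at C6 by the unhindered γ-carbon of the dienolate, with silyl transfer turning over the catalyst; the new C6 stereocenter (probably trans to the aryl group) is not controlled and is erased in step 11, while C2 and C3 are untouched because no base is present and C3 is no longer α to a carbonyl group.

**Step 11**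
Reactants: 15 silyl enol ether from step 10
Product: 16 tert-butyl 4-[(2R,3R)-2-[2,5-bis(benzyloxy)-4-methoxyphenyl]-3-methoxy-4-oxo-3,4-dihydro-2H-pyran-6-yl]-2,3-dimethoxybut-2-enoate (E/Z mixture)
Conditions: Pd(OAc)2 (1.1 equiv, divalent palladium), MeCN, 25 °C
Reagents that add atoms: none
Why: Saegusa–Ito oxidation through the C5 palladium enolate and β-hydride loss from C6 should restore the vinylogous ester regiospecifically under neutral conditions that leave C2 and C3 alone.

**Step 12**
Reactants: 16 tert-butyl ester from step 11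
Product: 19 (2R,3R)-2-[2,5-bis(benzyloxy)-4-methoxyphenyl]-5-hydroxy-3,6,7-trimethoxy-2,3-dihydro-4H-chromen-4-one, via acid 17 (not isolated), via mixed anhydride 18 (not isolated)
Conditions: CF3CO2H, CH2Cl2, 0 °C, then evaporation; (CF3CO)2O (1.1 equiv), Et3N, CH2Cl2, 0 → 25 °C; aq. NaHCO3
Reagents that add atoms: none
Why: Acidolysis of the tert-butyl ester and mixed-anhydride activation should trigger the anhydride-mediated cycloaromatisation known for dienoic acids (intramolecular acylation of C5 of the vinylogous ester, directly or by six-electron electrocyclisation of the derived dienylketene, then tautomerisation), which fixes the ring A pattern because the acyl carbon becomes C5–OH next to the ketone, the two methoxy carbons become C6 and C7 and the methylene becomes C8–H.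

**Step 13**
Reactants: 19 dibenzyl ether from step 12
Product: 20 (2R,3R)-2-(2,5-dihydroxy-4-methoxyphenyl)-5-hydroxy-3,6,7-trimethoxy-2,3-dihydro-4H-chromen-4-one (CNP0257825.1)
Conditions: H2 (1 atm), 10% Pd/C, EtOAc, 25 °C, argon work-up
Reagents that add atoms: none
Why: Hydrogenolysis of the two aryl benzyl ethers over palladium is neutral and should leave the base-sensitive trans-flavanonol, its aryl ketone and the benzylic C2–O1 bond intact if stopped at the calculated uptake.

**Compound list**
1 | 2-methoxybenzene-1,4-diol (methoxyhydroquinone) | COc1cc(O)ccc1O | starting material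
2 | 1,4-bis(benzyloxy)-2-methoxybenzene | COc1cc(OCc2ccccc2)ccc1OCc1ccccc1 | intermediate
3 | 2,5-bis(benzyloxy)-4-methoxybenzaldehyde | COc1cc(OCc2ccccc2)c(C=O)cc1OCc1ccccc1 | intermediate
4 | N,2-dimethoxy-N-methylacetamide | COCC(=O)N(C)OC | starting material
5 | 1-methoxybut-3-yn-2-one | COCC(=O)C#C | intermediate
6 | (E)-1,4-dimethoxybut-3-en-2-one | CO/C=C/C(=O)COC | intermediate
7 | (1Z,3E)-2-(tert-butyldimethylsilyloxy)-1,4-dimethoxybuta-1,3-diene | CO/C=C/C(O[Si](C)(C)C(C)(C)C)=C/OC | intermediate
8 | (2R,3S,6R)-2-[2,5-bis(benzyloxy)-4-methoxyphenyl]-4-(tert-butyldimethylsilyloxy)-3,6-dimethoxy-3,6-dihydro-2H-pyran (all-cis cycloadduct) | COc1cc(OCc2ccccc2)c([C@H]2O[C@@H](OC)C=C(O[Si](C)(C)C(C)(C)C)[C@H]2OC)cc1OCc1ccccc1 | intermediate (not isolated)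
9 | (2R,3S)-2-[2,5-bis(benzyloxy)-4-methoxyphenyl]-3-methoxy-2,3-dihydro-4H-pyran-4-one (2,3-cis) | COc1cc(OCc2ccccc2)c([C@H]2OC=CC(=O)[C@H]2OC)cc1OCc1ccccc1 | intermediate (not isolated)
10 | (2R,3R)-2-[2,5-bis(benzyloxy)-4-methoxyphenyl]-3-methoxy-2,3-dihydro-4H-pyran-4-one (2,3-trans) | COc1cc(OCc2ccccc2)c([C@H]2OC=CC(=O)[C@@H]2OC)cc1OCc1ccccc1 | intermediate
11 | tert-butyl methoxyacetate | COCC(=O)OC(C)(C)C | starting material
12 | tert-butyl 2-methoxy-3-oxobutanoate (racemic) | COC(C(C)=O)C(=O)OC(C)(C)C | intermediate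
13 | tert-butyl 2,3-dimethoxybut-2-enoate (E/Z mixture) | COC(C)=C(OC)C(=O)OC(C)(C)C | intermediate
14 | [(1-tert-butoxy-2,3-dimethoxybuta-1,3-dien-1-yl)oxy]trimethylsilane (ketene acetal geometry not defined) | C=C(OC)C(OC)=C(OC(C)(C)C)O[Si](C)(C)C | intermediate
15 | tert-butyl 4-[(2R,3R)-2-[2,5-bis(benzyloxy)-4-methoxyphenyl]-3-methoxy-4-(trimethylsilyloxy)-3,6-dihydro-2H-pyran-6-yl]-2,3-dimethoxybut-2-enoate (C6 and alkene geometry not defined) | COc1cc(OCc2ccccc2)c([C@H]2OC(CC(OC)=C(OC)C(=O)OC(C)(C)C)C=C(O[Si](C)(C)C)[C@@H]2OC)cc1OCc1ccccc1 | intermediate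
16 | tert-butyl 4-[(2R,3R)-2-[2,5-bis(benzyloxy)-4-methoxyphenyl]-3-methoxy-4-oxo-3,4-dihydro-2H-pyran-6-yl]-2,3-dimethoxybut-2-enoate (alkene geometry not defined) | COc1cc(OCc2ccccc2)c([C@H]2OC(CC(OC)=C(OC)C(=O)OC(C)(C)C)=CC(=O)[C@@H]2OC)cc1OCc1ccccc1 | intermediate
17 | 4-[(2R,3R)-2-[2,5-bis(benzyloxy)-4-methoxyphenyl]-3-methoxy-4-oxo-3,4-dihydro-2H-pyran-6-yl]-2,3-dimethoxybut-2-enoic acid | COc1cc(OCc2ccccc2)c([C@H]2OC(CC(OC)=C(OC)C(O)=O)=CC(=O)[C@@H]2OC)cc1OCc1ccccc1 | intermediate (not isolated)
18 | mixed anhydride of 17 with trifluoroacetic acid | COc1cc(OCc2ccccc2)c([C@H]2OC(CC(OC)=C(OC)C(=O)OC(=O)C(F)(F)F)=CC(=O)[C@@H]2OC)cc1OCc1ccccc1 | intermediate (not isolated)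
19 | (2R,3R)-2-[2,5-bis(benzyloxy)-4-methoxyphenyl]-5-hydroxy-3,6,7-trimethoxy-2,3-dihydro-4H-chromen-4-one | COc1cc(OCc2ccccc2)c([C@H]2Oc3cc(OC)c(OC)c(O)c3C(=O)[C@@H]2OC)cc1OCc1ccccc1 | intermediate
20 | (2R,3R)-2-(2,5-dihydroxy-4-methoxyphenyl)-5-hydroxy-3,6,7-trimethoxy-2,3-dihydro-4H-chromen-4-one | COc1cc(O)c([C@H]2Oc3cc(OC)c(OC)c(O)c3C(=O)[C@@H]2OC)cc1O | target

**Totals**
Total steps: 13. Longest linear sequence: 8 steps (4 → 5 → 6 → 7 → 10 → 15 → 16 → 19 → 20; steps 3, 4, 5, 6, 10, 11, 12, 13).

**Steps most likely to fail**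

Step 6. The electron-rich aldehyde may react so slowly that the diene is lost to hydrolysis or oligomerisation, and an unselective background reaction may erode facial selectivity. Acid equilibration at C3 may also stop short of the trans compound. Fallback, setting out from 3 and returning at 9: C2 is fixed by an auxiliary-controlled aldol reaction and ring C is closed by oxa-Michael cyclisation. The dibutylboron enolate (Bu2BOTf, iPr2NEt, CH2Cl2, −78 °C) of (S)-4-benzyl-3-(2-methoxyacetyl)oxazolidin-2-one F1 (from (S)-4-benzyloxazolidin-2-one, n-BuLi and methoxyacetyl chloride) should add to 3 to give the syn-aldol adduct F2. Transamidation with Me3Al and MeNH(OMe)·HCl gives the N-methoxy-N-methylamide F3, and excess HC≡CMgBr gives the β-hydroxy ynone F4. AgOTf-catalysed 6-endo-dig addition of the hydroxyl group to the ynone then gives the 2,3-cis enone 9, which rejoins step 6 at the acid equilibration to 10.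

Step 10. The hindered, trioxygenated dienolate may attack through its α-carbon, or react too slowly, so that the silyl triflate instead degrades the acid-sensitive pyranone. Fallback, setting out from 10 and returning at 17: the four-carbon unit is delivered by a 2-silyloxyfuran, a more nucleophilic and strictly γ-selective donor, at the cost of one reductive step. Dimethyl squarate is reduced with LiAlH(OtBu)3 (THF, −78 °C) to 4-hydroxy-2,3-dimethoxycyclobut-2-en-1-one F5. Heating in toluene (electrocyclic opening to the hydroxyvinylketene, then lactonisation) gives 3,4-dimethoxyfuran-2(5H)-one F6, and Me3SiOTf/Et3N gives [(3,4-dimethoxyfuran-2-yl)oxy]trimethylsilane F7. Addition of F7 to 10 under Me3SiOTf catalysis gives the butenolide silyl enol ether F8, and Saegusa–Ito oxidation (Pd(OAc)2, MeCN) gives the butenolide enone F9. Zinc in acetic acid then cleaves the γ-acyloxy enone at the lactone C–O bond to give acid 17, with the Z geometry fixed by the lactone ring; 17 re-enters step 12 at the anhydride stage.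

Step 12. Ring closure may fail because C5 of the vinylogous ester is a weak nucleophile and the ketene may not form, while the β-alkoxyacrylic acid is lost to enol ether hydrolysis and decarboxylation. Fallback, setting out from 15 and returning at 19: ring A is closed at the ketone oxidation level and aromatised by dehydrogenation. Mild acid hydrolysis of the silyl enol ether (citric acid, MeOH) gives the tetrahydropyranone ester F10, and CF3CO2H gives the acid F11. (CF3CO)2O followed by BF3·OEt2 (acylation of the ketone enol by the mixed anhydride) gives the bicyclic β-diketone F12, and DDQ (1,4-dioxane, 60 °C) dehydrogenates it to phenol 19.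

**Further compounds**
F1 | step 6 | (S)-4-benzyl-3-(2-methoxyacetyl)oxazolidin-2-one | COCC(=O)N1[C@@H](Cc2ccccc2)COC1=O
F2 | step 6 | (4S)-4-benzyl-3-[(2S,3R)-3-[2,5-bis(benzyloxy)-4-methoxyphenyl]-3-hydroxy-2-methoxypropanoyl]oxazolidin-2-one | O=C1OC[C@H](Cc2ccccc2)N1C(=O)[C@@H](OC)[C@H](O)c1cc(OCc2ccccc2)c(OC)cc1OCc1ccccc1
F3 | step 6 | (2S,3R)-3-[2,5-bis(benzyloxy)-4-methoxyphenyl]-3-hydroxy-N,2-dimethoxy-N-methylpropanamide | CON(C)C(=O)[C@@H](OC)[C@H](O)c1cc(OCc2ccccc2)c(OC)cc1OCc1ccccc1
F4 | step 6 | (4S,5R)-5-[2,5-bis(benzyloxy)-4-methoxyphenyl]-5-hydroxy-4-methoxypent-1-yn-3-one | C#CC(=O)[C@@H](OC)[C@H](O)c1cc(OCc2ccccc2)c(OC)cc1OCc1ccccc1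
F5 | step 10 | 4-hydroxy-2,3-dimethoxycyclobut-2-en-1-one (racemic) | COC1=C(OC)C(O)C1=O
F6 | step 10 | 3,4-dimethoxyfuran-2(5H)-one | COC1=C(OC)C(=O)OC1
F7 | step 10 | [(3,4-dimethoxyfuran-2-yl)oxy]trimethylsilane | COc1coc(O[Si](C)(C)C)c1OC
F8 | step 10 | 5-[(2R,3R)-2-[2,5-bis(benzyloxy)-4-methoxyphenyl]-3-methoxy-4-(trimethylsilyloxy)-3,6-dihydro-2H-pyran-6-yl]-3,4-dimethoxyfuran-2(5H)-one (pyran C6 and furanone C5 not defined) | COc1cc(OCc2ccccc2)c([C@H]2OC(C3OC(=O)C(OC)=C3OC)C=C(O[Si](C)(C)C)[C@@H]2OC)cc1OCc1ccccc1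
F9 | step 10 | 5-[(2R,3R)-2-[2,5-bis(benzyloxy)-4-methoxyphenyl]-3-methoxy-4-oxo-3,4-dihydro-2H-pyran-6-yl]-3,4-dimethoxyfuran-2(5H)-one (furanone C5 not defined) | COc1cc(OCc2ccccc2)c([C@H]2OC(C3OC(=O)C(OC)=C3OC)=CC(=O)[C@@H]2OC)cc1OCc1ccccc1
F10 | step 12 | tert-butyl 4-[(5R,6R)-6-[2,5-bis(benzyloxy)-4-methoxyphenyl]-5-methoxy-4-oxotetrahydro-2H-pyran-2-yl]-2,3-dimethoxybut-2-enoate (pyran C2 and alkene geometry not defined) | COc1cc(OCc2ccccc2)c([C@H]2OC(CC(OC)=C(OC)C(=O)OC(C)(C)C)CC(=O)[C@@H]2OC)cc1OCc1ccccc1
F11 | step 12 | 4-[(5R,6R)-6-[2,5-bis(benzyloxy)-4-methoxyphenyl]-5-methoxy-4-oxotetrahydro-2H-pyran-2-yl]-2,3-dimethoxybut-2-enoic acid | COc1cc(OCc2ccccc2)c([C@H]2OC(CC(OC)=C(OC)C(O)=O)CC(=O)[C@@H]2OC)cc1OCc1ccccc1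
F12 | step 12 | (2R,3R)-2-[2,5-bis(benzyloxy)-4-methoxyphenyl]-3,6,7-trimethoxy-2,3,8,8a-tetrahydro-4H-chromene-4,5(4aH)-dione (C4a and C8a not defined) | COc1cc(OCc2ccccc2)c([C@H]2OC3CC(OC)=C(OC)C(=O)C3C(=O)[C@@H]2OC)cc1OCc1ccccc1
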